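The route rests on cutting ring C between C3 and C4. The O1–C2H(aryl)–C3H2–C4(=O) segment is read as an aldehyde C–H added across the C2=C3 bond of a 1-arylvinyl aryl ether. An enantioselective rhodium-catalysed intramolecular hydroacylation therefore closes the dihydropyranone ring, forms C3–C4 and sets C2 (S) by hydride delivery in one atom-economical operation. Its precursor is a hexasubstituted salicylaldehyde carrying prenyl, (R)-lavandulyl and two MOM ethers, whose phenol oxygen bears the 1-[2,4,6-tris(methoxymethoxy)phenyl]vinyl group. It is assembled from 2,4,6-trihydroxybenzaldehyde by iodide-selective Negishi coupling, Stille prenylation and gold-catalysed hydrophenoxylation of an arylalkyne.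

Key step: step 13

Remarks on the chemistry:
- The target is (2S) at C2 and (R) at the lavandulyl centre. The lavandulyl unit is made as (S)-lavandulol; the descriptor turns to R on attachment to the arene only because the CIP priorities change, the spatial arrangement staying the same.
- Assumption: the sense of induction of the rhodium catalyst cannot be assigned in advance. DTBM-SEGPHOS in step 13 stands for the ligand antipode that delivers hydride to the Re face of C2; which one does so is to be established by a test.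
- Abbreviations: MOM = methoxymethyl; prenyl = 3-methylbut-2-en-1-yl; lavandulyl = 5-methyl-2-(prop-1-en-2-yl)hex-4-en-1-yl.

Step 1
Reactants: 1 (4S)-4-benzyl-1,3-oxazolidin-2-one; 2 3-methylbut-2-enoyl chloride
Product: 4 (4S)-4-benzyl-3-(3-methylbut-2-enoyl)-1,3-oxazolidin-2-one, via lithium oxazolidinide 3 (not isolated)
Conditions: n-BuLi, THF, −78 °C; then 2, −78 → 0 °C
Reagents that add atoms: none
Why: N-acylation of the lithiated Evans oxazolidinone, the lithium amide route avoiding the vinylketene (deconjugation) pathway that amine bases open with this acyl chloride.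

Step 2
Reactants: 4 (4S)-4-benzyl-3-(3-methylbut-2-enoyl)-1,3-oxazolidin-2-one; 5 1-bromo-3-methylbut-2-ene (prenyl bromide)
Product: 7 (4S)-4-benzyl-3-[(2S)-5-methyl-2-(prop-1-en-2-yl)hex-4-enoyl]-1,3-oxazolidin-2-one, via sodium dienolate 6 (not isolated)
Conditions: NaN(SiMe3)2, THF, −78 °C; then 5, −78 → −40 °C
Reagents that add atoms: none
Why: Evans asymmetric alkylation in its deconjugative form: γ-deprotonation gives the chelated (Z)-dienolate 6, which should be alkylated at the α-carbon on the face opposite the benzyl group, setting the (S)-centre and moving the double bond into the isopropenyl position.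

Step 3
Reactants: 7 (4S)-4-benzyl-3-[(2S)-5-methyl-2-(prop-1-en-2-yl)hex-4-enoyl]-1,3-oxazolidin-2-one
Product: 8 (S)-lavandulol, (2S)-5-methyl-2-(prop-1-en-2-yl)hex-4-en-1-ol
Conditions: LiBH4, H2O (1 equiv), Et2O, 0 °C
Reagents that add atoms: none
Why: Reductive cleavage of the imide by LiBH4 should release the primary alcohol without touching the alkenes or the α-centre and return the auxiliary.

Step 4
Reactants: 8 (S)-lavandulol
Product: 9 (S)-lavandulyl iodide, (3S)-3-(iodomethyl)-2,6-dimethylhepta-1,5-diene
Conditions: I2, PPh3, imidazole, CH2Cl2, 0 °C → rt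
Reagents that add atoms: iodine, II
Why: Appel-type iodination converts the primary alcohol into the iodide by SN2 at CH2, the stereocentre not being involved.

Step 5
Reactants: 10 2,4,6-trihydroxybenzaldehyde
Product: 11 2,4,6-tris(methoxymethoxy)benzaldehyde
Conditions: NaH, MOMCl, DMF, 0 °C → rt
Reagents that add atoms: chloromethyl methyl ether (MOMCl), COCCl
Why: Williamson etherification of all three phenoxides with the hard electrophile MOMCl should give O-alkylation throughout.

Step 6
Reactants: 11 2,4,6-tris(methoxymethoxy)benzaldehyde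
Product: 12 2-ethynyl-1,3,5-tris(methoxymethoxy)benzene
Conditions: dimethyl (1-diazo-2-oxopropyl)phosphonate, K2CO3, MeOH, rt
Reagents that add atoms: dimethyl (1-diazo-2-oxopropyl)phosphonate (Ohira–Bestmann reagent), CC(=O)C(=[N+]=[N-])P(=O)(OC)OC
Why: Seyferth–Gilbert homologation with the Ohira–Bestmann reagent turns the aldehyde into the terminal alkyne under carbonate conditions that MOM ethers tolerate.

Step 7
Reactants: 10 2,4,6-trihydroxybenzaldehyde
Product: 13 2-hydroxy-4,6-bis(methoxymethoxy)benzaldehyde
Conditions: MOMCl (2.2 equiv), i-Pr2NEt, CH2Cl2, 0 °C → rt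
Reagents that add atoms: chloromethyl methyl ether (MOMCl), COCCl
Why: With an amine base only two phenols are etherified and the one left is locked in the hydrogen bond to the formyl group, which differentiates the oxygen that becomes O1.

Step 8
Reactants: 13 2-hydroxy-4,6-bis(methoxymethoxy)benzaldehyde
Product: 14 2-hydroxy-3-iodo-4,6-bis(methoxymethoxy)benzaldehyde
Conditions: [BnNMe3][ICl2], NaHCO3, CH2Cl2/MeOH, rt
Reagents that add atoms: benzyltrimethylammonium dichloroiodate, C[N+](C)(C)Cc1ccccc1.Cl[I-]Cl
Why: Electrophilic aromatic iodination with the dichloroiodate reagent should take place ortho to the free chelated phenol, the position that becomes C8.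

Step 9
Reactants: 14 2-hydroxy-3-iodo-4,6-bis(methoxymethoxy)benzaldehyde
Product: 15 3-bromo-6-hydroxy-5-iodo-2,4-bis(methoxymethoxy)benzaldehyde
Conditions: NBS, MeCN, 0 °C
Reagents that add atoms: N-bromosuccinimide, O=C1CCC(=O)N1Br
Why: Electrophilic aromatic bromination can only occur at the one remaining ring position (the future C6), which is activated by all three oxygens.

Step 10
Reactants: 15 3-bromo-6-hydroxy-5-iodo-2,4-bis(methoxymethoxy)benzaldehyde; 9 (S)-lavandulyl iodide
Product: 17 3-bromo-6-hydroxy-2,4-bis(methoxymethoxy)-5-[(2R)-5-methyl-2-(prop-1-en-2-yl)hex-4-en-1-yl]benzaldehyde, via lavandulylzinc iodide 16 (not isolated)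
Conditions: Zn dust, LiCl, THF, 40 °C (9 → 16); then slow addition to 15, Pd(OAc)2 (3 mol%), SPhos (6 mol%), THF, 25 °C
Reagents that add atoms: none
Why: Negishi sp2–sp3 cross-coupling: zinc insertion into the primary iodide gives 16, and zerovalent palladium with SPhos should couple it at the C–I bond, which undergoes oxidative addition far faster than C–Br, while slow addition lets coupling outrun protonolysis by the chelated phenol and the lavandulyl centre is untouched.

Step 11
Reactants: 17 3-bromo-6-hydroxy-2,4-bis(methoxymethoxy)-5-[(2R)-5-methyl-2-(prop-1-en-2-yl)hex-4-en-1-yl]benzaldehyde; 18 tributyl(3-methylbut-2-en-1-yl)stannane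
Product: 19 2-hydroxy-4,6-bis(methoxymethoxy)-3-[(2R)-5-methyl-2-(prop-1-en-2-yl)hex-4-en-1-yl]-5-(3-methylbut-2-en-1-yl)benzaldehyde
Conditions: Pd(PPh3)4 (10 mol%), DMF, 100 °C
Reagents that add atoms: none
Why: Stille coupling of the aryl bromide with the prenylstannane, in which reductive elimination at the less hindered allyl terminus should give the linear prenyl group.

Step 12
Reactants: 19 2-hydroxy-4,6-bis(methoxymethoxy)-3-[(2R)-lavandulyl]-5-prenylbenzaldehyde; 12 2-ethynyl-1,3,5-tris(methoxymethoxy)benzene
Product: 20 2,4-bis(methoxymethoxy)-3-(3-methylbut-2-en-1-yl)-5-[(2R)-5-methyl-2-(prop-1-en-2-yl)hex-4-en-1-yl]-6-({1-[2,4,6-tris(methoxymethoxy)phenyl]ethenyl}oxy)benzaldehyde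
Conditions: [Au(PPh3)(NTf2)] (5 mol%), 4 Å MS, toluene, 25–40 °C
Reagents that add atoms: none
Why: Gold-catalysed Markovnikov hydrophenoxylation of a terminal arylalkyne: monovalent gold activates the alkyne, the phenol oxygen should add to the internal carbon (cation stabilised by the trioxygenated ring) and protodeauration gives the 1-arylvinyl ether, a linear alkyne being the one electrophile this doubly flanked phenol can reach.

Step 13
Reactants: 20 the 1-arylvinyl ether aldehyde
Product: 21 (2S)-5,7-bis(methoxymethoxy)-8-[(2R)-5-methyl-2-(prop-1-en-2-yl)hex-4-en-1-yl]-6-(3-methylbut-2-en-1-yl)-2-[2,4,6-tris(methoxymethoxy)phenyl]-2,3-dihydro-4H-chromen-4-one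
Conditions: [Rh(cod)Cl]2 (2.5 mol%), DTBM-SEGPHOS (5.5 mol%, antipode that gives the (2S) product), Na[B(3,5-(CF3)2C6H3)4] (5 mol%), 1,4-dioxane, 80 °C
Reagents that add atoms: none
Why: Proposed new method: cationic monovalent rhodium should add oxidatively into the formyl C–H of 20, the hydride should insert the 1,1-disubstituted enol ether so that H goes to C2 and rhodium to the terminal carbon C3, and C–C reductive elimination from the seven-membered acyl–alkyl rhodacycle should form C3–C4 and release the catalyst. The closest known reaction type is the enantioselective rhodium-catalysed endo hydroacylation of ortho-(2-arylallyl)benzaldehydes to 3-aryl-1-tetralones, of which 20 is the oxa analogue (O1 in place of the benzylic CH2); aryl 1-arylvinyl ethers have not been shown in it, hence the label. Ring C closes in a 6-endo-trig mode, because the 5-exo alternative would require a tertiary alkyl rhodium at C2 and a quaternary centre. C2 is the only new stereocentre and is set under catalyst control: the chiral bisphosphine must direct hydride to the Re face of C2 to give 2S, the remote lavandulyl centre having no say. The step needs anti-Markovnikov regioselectivity, facial selectivity and chemoselectivity against decarbonylation; the unhindered CH2 terminus, the ligand pocket and chelation of the acyl rhodium hydride by the alkene and the flanking ether oxygens should secure them, the enol ether has no allylic hydrogen so the alkene isomerisation that plagues related substrates is impossible, and the prenyl and lavandulyl alkenes sit meta to the formyl group and cannot reach it.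

Step 14
Reactants: 21 the pentakis-MOM flavanone
Product: 23 (2S)-5,7-dihydroxy-8-[(2R)-5-methyl-2-(prop-1-en-2-yl)hex-4-en-1-yl]-6-(3-methylbut-2-en-1-yl)-2-(2,4,6-trihydroxyphenyl)-2,3-dihydro-4H-chromen-4-one (CNP0163831.1), via pentakis(trimethylsilyl) ether 22 (not isolated)
Conditions: Me3SiOTf, 2,2'-bipyridyl, MeCN, 0 °C → rt; then H2O
Reagents that add atoms: none
Why: Silyl triflate/2,2'-bipyridyl cleavage of aromatic MOM ethers proceeds through the aryl silyl ethers 22, which water hydrolyses, and the buffered non-protic medium should spare the prenyl and lavandulyl alkenes and the labile benzylic C2–O1 bond so that 2S is kept.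

Compound list
1 | (4S)-4-benzyl-1,3-oxazolidin-2-one | O=C1N[C@@H](Cc2ccccc2)CO1 | starting material
2 | 3-methylbut-2-enoyl chloride | CC(C)=CC(Cl)=O | starting material
3 | lithium (4S)-4-benzyl-2-oxo-1,3-oxazolidin-3-ide | [Li]N1[C@@H](Cc2ccccc2)COC1=O | intermediate
4 | (4S)-4-benzyl-3-(3-methylbut-2-enoyl)-1,3-oxazolidin-2-one | CC(C)=CC(=O)N1[C@@H](Cc2ccccc2)COC1=O | intermediate
5 | 1-bromo-3-methylbut-2-ene | CC(C)=CCBr | starting material
6 | sodium (Z)-dienolate of 4 | [Na+].C=C(C)/C=C(\[O-])N1[C@@H](Cc2ccccc2)COC1=O | intermediate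
7 | (4S)-4-benzyl-3-[(2S)-5-methyl-2-(prop-1-en-2-yl)hex-4-enoyl]-1,3-oxazolidin-2-one | C=C(C)[C@H](CC=C(C)C)C(=O)N1[C@@H](Cc2ccccc2)COC1=O | intermediate
8 | (S)-lavandulol, (2S)-5-methyl-2-(prop-1-en-2-yl)hex-4-en-1-ol | C=C(C)[C@H](CC=C(C)C)CO | intermediate
9 | (S)-lavandulyl iodide, (3S)-3-(iodomethyl)-2,6-dimethylhepta-1,5-diene | C=C(C)[C@H](CC=C(C)C)CI | intermediate
10 | 2,4,6-trihydroxybenzaldehyde | O=Cc1c(O)cc(O)cc1O | starting material
11 | 2,4,6-tris(methoxymethoxy)benzaldehyde | O=Cc1c(OCOC)cc(OCOC)cc1OCOC | intermediate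
12 | 2-ethynyl-1,3,5-tris(methoxymethoxy)benzene | C#Cc1c(OCOC)cc(OCOC)cc1OCOC | intermediate
13 | 2-hydroxy-4,6-bis(methoxymethoxy)benzaldehyde | O=Cc1c(O)cc(OCOC)cc1OCOC | intermediate
14 | 2-hydroxy-3-iodo-4,6-bis(methoxymethoxy)benzaldehyde | O=Cc1c(O)c(I)c(OCOC)cc1OCOC | intermediate
15 | 3-bromo-6-hydroxy-5-iodo-2,4-bis(methoxymethoxy)benzaldehyde | O=Cc1c(O)c(I)c(OCOC)c(Br)c1OCOC | intermediate
16 | [(2S)-5-methyl-2-(prop-1-en-2-yl)hex-4-en-1-yl]zinc iodide | C=C(C)[C@H](CC=C(C)C)C[Zn]I | intermediate
17 | 3-bromo-6-hydroxy-2,4-bis(methoxymethoxy)-5-[(2R)-5-methyl-2-(prop-1-en-2-yl)hex-4-en-1-yl]benzaldehyde | C=C(C)[C@H](CC=C(C)C)Cc1c(O)c(C=O)c(OCOC)c(Br)c1OCOC | intermediate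
18 | tributyl(3-methylbut-2-en-1-yl)stannane | CC(C)=CC[Sn](CCCC)(CCCC)CCCC | starting material
19 | 2-hydroxy-4,6-bis(methoxymethoxy)-3-[(2R)-5-methyl-2-(prop-1-en-2-yl)hex-4-en-1-yl]-5-(3-methylbut-2-en-1-yl)benzaldehyde | C=C(C)[C@H](CC=C(C)C)Cc1c(O)c(C=O)c(OCOC)c(CC=C(C)C)c1OCOC | intermediate
20 | 2,4-bis(methoxymethoxy)-3-(3-methylbut-2-en-1-yl)-5-[(2R)-5-methyl-2-(prop-1-en-2-yl)hex-4-en-1-yl]-6-({1-[2,4,6-tris(methoxymethoxy)phenyl]ethenyl}oxy)benzaldehyde | C=C(C)[C@H](CC=C(C)C)Cc1c(OC(=C)c2c(OCOC)cc(OCOC)cc2OCOC)c(C=O)c(OCOC)c(CC=C(C)C)c1OCOC | intermediate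
21 | (2S)-5,7-bis(methoxymethoxy)-8-[(2R)-5-methyl-2-(prop-1-en-2-yl)hex-4-en-1-yl]-6-(3-methylbut-2-en-1-yl)-2-[2,4,6-tris(methoxymethoxy)phenyl]-2,3-dihydro-4H-chromen-4-one | C=C(C)[C@H](CC=C(C)C)Cc1c(OCOC)c(CC=C(C)C)c(OCOC)c2c1O[C@H](c1c(OCOC)cc(OCOC)cc1OCOC)CC2=O | intermediate
22 | pentakis(trimethylsilyl) ether of 23 | C=C(C)[C@H](CC=C(C)C)Cc1c(O[Si](C)(C)C)c(CC=C(C)C)c(O[Si](C)(C)C)c2c1O[C@H](c1c(O[Si](C)(C)C)cc(O[Si](C)(C)C)cc1O[Si](C)(C)C)CC2=O | intermediate
23 | (2S)-5,7-dihydroxy-8-[(2R)-5-methyl-2-(prop-1-en-2-yl)hex-4-en-1-yl]-6-(3-methylbut-2-en-1-yl)-2-(2,4,6-trihydroxyphenyl)-2,3-dihydro-4H-chromen-4-one | C=C(C)[C@H](CC=C(C)C)Cc1c(O)c(CC=C(C)C)c(O)c2c1O[C@H](c1c(O)cc(O)cc1O)CC2=O | target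

Total step count: 14.
Longest linear sequence: 9 steps (steps 1–4 and 10–14).

Steps most likely to fail

1. Step 13 (labelled step). Migratory insertion at the hindered 1,1-disubstituted enol ether may be too slow, so that decarbonylation of the acyl rhodium hydride takes over. The C3-bound alkyl rhodium may lose the β-aryloxide instead of undergoing reductive elimination. Hydride delivery may also show poor facial selectivity. The fallback sets out from 20 and closes the same C3–C4 bond by a radical chain of known type: tert-dodecanethiol as polarity-reversal catalyst with di-tert-butyl hyponitrite (or AIBN) in 1,4-dioxane at 60–80 °C should abstract the formyl hydrogen, the aroyl radical should add 6-endo to the terminal carbon of the enol ether, and the tertiary benzylic C2 radical should take hydrogen from the thiol without facial control. This should give 21 together with its C2 epimer, (2R)-5,7-bis(methoxymethoxy)-8-[(2R)-5-methyl-2-(prop-1-en-2-yl)hex-4-en-1-yl]-6-(3-methylbut-2-en-1-yl)-2-[2,4,6-tris(methoxymethoxy)phenyl]-2,3-dihydro-4H-chromen-4-one F1. Because the lavandulyl centre is fixed the two are diastereomers, to be separated by preparative HPLC (on a chiral stationary phase if needed). The route is rejoined at 21.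

2. Step 12. An ortho MOM ether oxygen of 12 may cyclise onto the gold-activated alkyne (benzofuran formation), or adventitious acid may add the phenol of 19 to its neighbouring isopropenyl group (chroman formation), in place of the intermolecular O–H addition. The fallback sets out from 12 and 19 and forms the same C–O bond by oxidative copper coupling instead of π-acid addition. Alkyne 12 is converted by α-selective copper-catalysed protoboration (B2pin2, MeOH, NaOt-Bu, [CuCl(SIMes)] with SIMes = 1,3-dimesitylimidazolidin-2-ylidene, THF) into 4,4,5,5-tetramethyl-2-{1-[2,4,6-tris(methoxymethoxy)phenyl]ethenyl}-1,3,2-dioxaborolane F2. Chan–Lam–Evans coupling of F2 with phenol 19 (Cu(OAc)2, pyridine, 4 Å MS, air, CH2Cl2, rt) should give 20, where the route is rejoined.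

3. Step 10. Protonolysis of the organozinc by the acidic chelated phenol, or β-hydride elimination from the β-branched alkylpalladium, may outrun the coupling. The fallback sets out from 9 and 15 and replaces the zinc reagent by a boron nucleophile that tolerates the phenol as its phenoxide. Iodide 9 is borylated under copper catalysis (B2pin2, CuI, PPh3, LiOMe, DMF, rt) to 4,4,5,5-tetramethyl-2-[(2S)-5-methyl-2-(prop-1-en-2-yl)hex-4-en-1-yl]-1,3,2-dioxaborolane F3. Suzuki–Miyaura coupling of F3 with 15 at the C–I bond (Pd(OAc)2, RuPhos, K3PO4, toluene/H2O, 80 °C) should give 17, where the route is rejoined.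

Further compounds
F1 | step 13 | (2R)-5,7-bis(methoxymethoxy)-8-[(2R)-5-methyl-2-(prop-1-en-2-yl)hex-4-en-1-yl]-6-(3-methylbut-2-en-1-yl)-2-[2,4,6-tris(methoxymethoxy)phenyl]-2,3-dihydro-4H-chromen-4-one | C=C(C)[C@H](CC=C(C)C)Cc1c(OCOC)c(CC=C(C)C)c(OCOC)c2c1O[C@@H](c1c(OCOC)cc(OCOC)cc1OCOC)CC2=O
F2 | step 12 | 4,4,5,5-tetramethyl-2-{1-[2,4,6-tris(methoxymethoxy)phenyl]ethenyl}-1,3,2-dioxaborolane | C=C(B1OC(C)(C)C(C)(C)O1)c1c(OCOC)cc(OCOC)cc1OCOC
F3 | step 10 | 4,4,5,5-tetramethyl-2-[(2S)-5-methyl-2-(prop-1-en-2-yl)hex-4-en-1-yl]-1,3,2-dioxaborolane | C=C(C)[C@H](CC=C(C)C)CB1OC(C)(C)C(C)(C)O1
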